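Readings and results were computed for an exercise, noise included.

Friday's run ended at 63.2 mM of product on 300 mM of starting material, after readings that had stopped rising beyond the scatter from 35 min on. I kept that as a fraction, 21.1%, and called product at the flat end over starting material charged the plateau share. Thursday's flask repeats Friday's charge, so this share was my first way to its yield.

| setting | Friday's | Wednesday's | Monday's | Sunday's | Thursday's |
|---|---|---|---|---|---|
| starting material | 300 mM | 180 mM | 300 mM | 600 mM | 300 mM |
| coupling partner | 750 mM | 630 mM | 380 mM | 750 mM | 750 mM |
| time |  |  |  |  | 140 min |

| run | time / min | [product] / mM |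
|---|---|---|
| Friday's run | 7.0 | 22.6 |
| Friday's run | 14 | 43.8 |
| Friday's run | 21 | 50.2 |
| Friday's run | 28 | 56.1 |
| Friday's run | 35 | 63.0 |
| Friday's run | 42 | 62.6 |
| Friday's run | 49 | 62.3 |
| Friday's run | 56 | 63.2 |
| Wednesday's run | 7.0 | 12.3 |
| Wednesday's run | 14 | 21.0 |
| Wednesday's run | 21 | 27.0 |
| Wednesday's run | 28 | 32.3 |
| Wednesday's run | 35 | 33.7 |
| Wednesday's run | 42 | 38.4 |
| Wednesday's run | 49 | 36.4 |
| Wednesday's run | 56 | 34.8 |
| Monday's run | 7.0 | 16.9 |
| Monday's run | 14 | 27.1 |
| Monday's run | 21 | 37.4 |
| Monday's run | 28 | 42.4 |
| Monday's run | 35 | 43.2 |
| Monday's run | 42 | 45.9 |
| Monday's run | 49 | 46.1 |
| Monday's run | 56 | 48.1 |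
| Sunday's run | 7.0 | 45.9 |
| Sunday's run | 14 | 82.6 |
| Sunday's run | 21 | 98.1 |
| Sunday's run | 28 | 111.3 |
| Sunday's run | 35 | 117.8 |
| Sunday's run | 42 | 124.3 |
| Sunday's run | 49 | 124.3 |
| Sunday's run | 56 | 126.9 |

(readings scatter by 2 mM)

- Overall: starting material + coupling partner -> product.
- Constant volume, constant temperature.
- "The second partner" is coupling partner.
- An order is taken over about fifteen percent of the charge, up and down.

- reaction order in [coupling partner] at the outset, round the charge of the Friday's run, defined at two percent of the starting material turned into product
- reaction order in [starting material] at the outset, round the charge of the Friday's run, defined at two percent of the starting material turned into product (one fixed amount of product, the same in the runs compared)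
- product in the Thursday's run at 140 min, as a share of the starting material charged

My second way came from a different flask. Sunday's run held twice the starting material of Friday's run at the same coupling partner, and its last reading gave a share of 21.2%. In logarithms, the charge rose by 0.301 and the last reading by 0.303, a power of 1.01. The two ways agreed, so I trusted the share for Thursday's flask. Monday's run, with less coupling partner and the same starting material, gave a share of 16.0% at its last reading, lower than Friday's, which is a power of 0.402 in coupling partner.

For the orders, the first readings gave me powers of 1.02 in starting material and 0.427 in coupling partner, close to the powers from the last readings. But the orders are asked at one fixed amount of product, and there I held the first readings to be the ones that cheated. They compare runs at one clock time, with 45.9 mM made in Sunday's run and 22.6 mM in Friday's, and not at one amount of product. Friday's first reading already stands at 7.53% of the charge, past the point asked about.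

The forecast gave 0.4 in coupling partner, 1 in starting material and 21.2% for Thursday's flask, holding that “Early rate and plateau therefore scale together”. Its order in coupling partner is a little below my 0.427.

Thursday's flask gave 22.3% at 140 min, against the plateau share of 21.1% read from Friday's last reading at 56 min, a reading that scatters by 0.667% of the charge, and the orders came out at 0.56 in coupling partner and 0.78 in starting material.

    starting material ⇌ intermediate (0.1224 /min, 0.09840 /min)
    intermediate + coupling partner → product (0.1044 /M/min)
    starting material → decomposed substrate (0.1044 /min)
    2 coupling partner → lost reagent (0.05718 /M/min)

In a run of Thursday's charge with the loss to decomposed substrate taken away, the share at 140 min was 56.5%, which is 0.428 in powers of ten above Friday's plateau share. The loss of starting material to decomposed substrate therefore cost Thursday's flask 34 percentage points, which is 44% of what is missing.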